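(The data come from a simulation on assumed constants; scatter was added.)

The two substrates are charged as a racemate, and mirror images differ in nothing except towards the single-handed free catalyst. So the excess e of left-handed over right-handed product, their difference over their sum, has zero as its symmetric value, and we measure everything from there.

| setting | Wednesday's | Saturday's | flask |
|---|---|---|---|
| left-handed substrate | 40 mM | 40 mM | 40 mM |
| right-handed substrate | 40 mM | 40 mM | 40 mM |
| partner | 170 mM | 260 mM | 120 mM |
| precatalyst | 31 µM | 31 µM | 31 µM |
| remark | run made earlier | run made earlier |  |
| time |  |  | 25 h |

| run | time / h | left-handed product / % | right-handed product / % |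
|---|---|---|---|
| Wednesday's | 2.50 | 3.4 | 2.9 |
| Wednesday's | 5.00 | 6.7 | 6.3 |
| Wednesday's | 8.00 | 8.1 | 8.5 |
| Wednesday's | 10.0 | 10.4 | 9.0 |
| Wednesday's | 12.0 | 9.3 | 10.0 |
| Wednesday's | 15.0 | 10.3 | 10.2 |
| Saturday's | 1.33 | 3.8 | 2.5 |
| Saturday's | 2.00 | 5.8 | 3.8 |
| Saturday's | 3.00 | 7.9 | 6.4 |
| Saturday's | 5.00 | 12.1 | 10.9 |
| Saturday's | 10.0 | 14.7 | 13.7 |
| Saturday's | 15.0 | 15.7 | 15.2 |

(each reading ± 0.5 percentage points)

* excess of left-handed product over right-handed product in the product at 30 min
* excess of left-handed product over right-handed product in the product at 25 h
* part of the left-handed substrate and right-handed substrate charged together that has reacted at 25 h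

- free catalyst is single-handed; left-handed substrate and right-handed substrate are mirror images of each other, charged as a racemate, each of them at the stated concentration
- an excess is below zero if the other one leads

Take first the main step by itself. Both hands use the same partner and the same free catalyst, so the ratio of their rates, the selectivity factor, contains neither charge, and while little has reacted e stays nearly flat.

Saturday's run is not flat. Its first two readings pooled give 20.8 % at a mean time of 1.67 h, and the next two give 7.24 % at 4.00 h.

So we add a second process, the products passing into each other, which draws e towards zero. We describe the fall in these readings by an apparent rate λ, taking ln e as a straight line, although new product keeps arriving meanwhile: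

λ = ln(early e / later e) / (time between) = 0.451 h⁻¹

Taken as first-order, this passing holds no charge either, so we carry the line to the new flask and run it back to 30 min. This gives the early excess E, our estimate of the excess at that time, which we expect to carry over to another partner charge:

E = 35.1 %

With a scatter of 0.5 percentage points per reading, this is a rough figure.

Now the rest. The readings of both runs level off, and their last sums of the two products stand in a ratio of 1.51 against 1.53 for the partner. Scaling Wednesday's level to the new partner charge gives us 14.5 % reacted. Since 1/λ = 2.22 h is far shorter than 25 h, we put the late excess near zero.

For the early excess, the late excess and the reacted part, the forecast gives 15 %, 1 % and 16 %, holding that “the initial excess is about 15%, though noisy”. Our early excess differs from the forecast's, while our late excess and reacted part lie close to its figures.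

In the same order, the flask gives 34.5 %, 0.175 % and 15.3 %.

    left-handed substrate ⇌ right-handed substrate (k = 0.200 h⁻¹)
    left-handed product ⇌ right-handed product (k = 0.480 h⁻¹)
    partner + free catalyst + left-handed substrate → free catalyst + left-handed product (k = 52000 M⁻² h⁻¹)
    partner + precatalyst → free catalyst + spent reagent (k = 1.40 M⁻¹ h⁻¹)
    partner + free catalyst + right-handed substrate → free catalyst + right-handed product (k = 22000 M⁻² h⁻¹)
    free catalyst → spent catalyst (k = 0.760 h⁻¹)

The flask's early excess of 34.5 % stands beside our E of 35.1 %, and the forecast's 15 % lies lower. For the same flask charged with 480 mM of partner, E of 35.1 % stands against a simulated 33.9 % at 30 min, while the reacted part of that flask reaches 48.9 % by 25 h. The reacted part of our flask stops low mainly because of the passing of free catalyst into spent catalyst: the same flask without that step has reacted 79.0 % by 25 h, against 15.3 %.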